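**Retrosynthetic overview**
1. The target is reached by acidolysis of a tert-butyl ester, two aryl methoxymethyl ethers and one silyl ether; the aryl ketone comes from an aryllithium and a Weinreb amide.
2. The oxepine is the only ring that is built (the arene is bought as hydroquinone). It is formed in one operation by a [5+2] oxa-Michael/intramolecular Wittig annulation that makes O1–C7 and C5=C6 from a γ-lactol (O1, C2–C5) and a 1-alkyl alkenylphosphonium salt (C6, C7 and the whole side chain).
3. Enabling feature: in the 2,3,4,7-tetrahydrooxepine ring, O1 is joined through the C7 methylene to alkene carbon C6 (allylic ether O1–C7–C6=C5), and C5 is a CH three carbons away from carbinol carbon C2. This is the retron of alkoxide addition to a vinylphosphonium salt followed by Wittig closure onto a γ-hydroxy aldehyde.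
4. The lactol comes from ozonolysis of a butenyl chain; the C2 stereocentre comes from a copper bis(oxazoline)-catalysed Mukaiyama aldol of a silyl ketene thioacetal with an α-keto tert-butyl ester; the thioester is exchanged for the Weinreb amide.
5. The phosphonium salt comes from 6-methylhept-5-en-2-one by (E)-selective SeO2 allylic oxidation, silylation, kinetic enol triflate formation and palladium-catalysed P–C coupling.

Key step: step 10

Assumption: the γ-hydroxy aldehyde used in the key step exists as a mixture of lactol anomers and is used as such, because it equilibrates with the open form under base.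

**Route**

Step 1
Reactants: 1 di-tert-butyl oxalate; 2 but-3-enylmagnesium bromide
Product: 4 tert-butyl 2-oxohex-5-enoate, via magnesium hemiketalate 3 (not isolated)
Conditions: THF, −78 °C; then aq. NH4Cl
Reagents that add atoms: none
Why: Mono-addition of a Grignard reagent to a dialkyl oxalate at low temperature stops at the chelated tetrahedral adduct 3, which collapses to the α-keto ester only on quench, so over-addition should be avoided.

Step 2
Reactants: 5 S-ethyl thioacetate
Product: 7 1-(ethylsulfanyl)-1-(trimethylsilyloxy)ethene, via lithium enolate 6 (not isolated)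
Conditions: LiN(i-Pr)2, THF, −78 °C; then TMSCl
Reagents that add atoms: chlorotrimethylsilane, C[Si](C)(C)Cl
Why: Kinetic enolisation and O-silylation of a thioester is the standard preparation of a silyl ketene thioacetal for Mukaiyama aldol chemistry.

Step 3
Reactants: 4 tert-butyl 2-oxohex-5-enoate; 7 1-(ethylsulfanyl)-1-(trimethylsilyloxy)ethene
Product: 9 tert-butyl (2S)-2-[2-(ethylsulfanyl)-2-oxoethyl]-2-hydroxyhex-5-enoate, via trimethylsilyl ether 8 (not isolated)
Conditions: Cu(OTf)2 (10 mol%), (S,S)-tert-butyl-bis(oxazoline) ligand (11 mol%), THF, −78 °C; then 1 M HCl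
Reagents that add atoms: none
Why: This is an enantioselective Mukaiyama aldol addition to an α-keto ester chelated to the divalent copper bis(oxazoline) Lewis acid, in which the tert-butyl groups of the (S,S)-ligand shield the re face of the square-planar chelate so that attack on the si face should set the (S)-configured fully substituted carbinol carbon.

Step 4
Reactants: 9 tert-butyl (2S)-2-[2-(ethylsulfanyl)-2-oxoethyl]-2-hydroxyhex-5-enoate
Product: 10 tert-butyl (2S)-2-hydroxy-2-{2-[methoxy(methyl)amino]-2-oxoethyl}hex-5-enoate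
Conditions: MeNHOMe·HCl, AgOCOCF3, i-Pr2NEt, THF, 0 °C to rt
Reagents that add atoms: N,O-dimethylhydroxylamine hydrochloride, CNOC.Cl
Why: Thiophilic activation of the thioester by monovalent silver (Masamune-type thioester aminolysis) should give the Weinreb amide while the hindered tert-butyl ester and the tertiary alcohol stay untouched, and it replaces a retro-aldol-prone acyl group by a base-robust one.

Step 5
Reactants: 10 tert-butyl (2S)-2-hydroxy-2-{2-[methoxy(methyl)amino]-2-oxoethyl}hex-5-enoate
Product: 12 tert-butyl (2S)-5-hydroxy-2-{2-[methoxy(methyl)amino]-2-oxoethyl}oxolane-2-carboxylate (anomer mixture), via secondary ozonide 11 (not isolated)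
Conditions: O3, CH2Cl2, −78 °C; then PPh3, −78 °C to rt
Reagents that add atoms: ozone, [O-][O+]=O
Why: Ozonolysis with reductive work-up cleaves the only alkene to the aldehyde, which should close onto the tertiary hydroxyl as the five-membered lactol without touching the stereocentre.

Step 6
Reactants: 13 6-methylhept-5-en-2-one
Product: 14 (5E)-7-hydroxy-6-methylhept-5-en-2-one
Conditions: SeO2 (cat.), t-BuOOH, salicylic acid (cat.), CH2Cl2, rt
Reagents that add atoms: tert-butyl hydroperoxide, CC(C)(C)OO (oxygen relayed through SeO2, O=[Se]=O)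
Why: Selenium dioxide allylic oxidation (ene reaction, then [2,3]-sigmatropic shift) of a gem-dimethyl trisubstituted alkene hydroxylates the methyl group trans to the chain, which should set the (E)-allylic alcohol.

Step 7
Reactants: 14 (5E)-7-hydroxy-6-methylhept-5-en-2-one
Product: 15 (5E)-7-(tert-butyldimethylsilyloxy)-6-methylhept-5-en-2-one
Conditions: TBSCl, imidazole, CH2Cl2, 0 °C to rt
Reagents that add atoms: tert-butyldimethylsilyl chloride, CC(C)(C)[Si](C)(C)Cl
Why: Standard silylation of a primary alcohol gives an ether that tolerates the strong bases used later.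

Step 8
Reactants: 15 (5E)-7-(tert-butyldimethylsilyloxy)-6-methylhept-5-en-2-one
Product: 17 (5E)-7-(tert-butyldimethylsilyloxy)-6-methylhepta-1,5-dien-2-yl trifluoromethanesulfonate, via potassium enolate 16 (not isolated)
Conditions: KN(SiMe3)2, THF, −78 °C; then PhNTf2, −78 to 0 °C
Reagents that add atoms: N-phenylbis(trifluoromethanesulfonimide), O=S(=O)(N(c1ccccc1)S(=O)(=O)C(F)(F)F)C(F)(F)F
Why: Kinetic deprotonation of a methyl ketone by a hindered amide base occurs at the methyl group, and O-triflation of the enolate should give the 2-triflyloxy-1-alkene, with any internal isomer removed by chromatography.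

Step 9
Reactants: 17 (5E)-7-(tert-butyldimethylsilyloxy)-6-methylhepta-1,5-dien-2-yl trifluoromethanesulfonate
Product: 18 [(5E)-7-(tert-butyldimethylsilyloxy)-6-methylhepta-1,5-dien-2-yl]triphenylphosphonium trifluoromethanesulfonate
Conditions: PPh3, Pd(PPh3)4 (3 mol%), THF, 65 °C
Reagents that add atoms: triphenylphosphine, c1ccc(cc1)P(c1ccccc1)c1ccccc1
Why: Zerovalent palladium-catalysed coupling of alkenyl triflates with triphenylphosphine (oxidative addition, then P–C reductive elimination) is a known route to alkenylphosphonium triflates and should leave the silyl ether and the trisubstituted alkene untouched.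

Step 10
Reactants: 12 tert-butyl (2S)-5-hydroxy-2-{2-[methoxy(methyl)amino]-2-oxoethyl}oxolane-2-carboxylate; 18 [(5E)-7-(tert-butyldimethylsilyloxy)-6-methylhepta-1,5-dien-2-yl]triphenylphosphonium trifluoromethanesulfonate
Product: 21 tert-butyl (2S)-6-[(3E)-5-(tert-butyldimethylsilyloxy)-4-methylpent-3-en-1-yl]-2-{2-[methoxy(methyl)amino]-2-oxoethyl}-2,3,4,7-tetrahydrooxepine-2-carboxylate, via sodium alkoxide 19 (not isolated), via phosphorus ylide 20 (not isolated)
Conditions: NaH, THF, 0 °C; then 18, THF/DMF, rt to 60 °C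
Reagents that add atoms: none
Why: Proposed new method: deprotonation of lactol 12 gives, by ring–chain tautomerism, the tertiary sodium alkoxide 19 with a free aldehyde; its conjugate addition to the unsubstituted terminus of alkenylphosphonium salt 18 forms the O1–C7 bond and the non-stabilised ylide 20 at C6, which attacks the C5 aldehyde and, after collapse of the oxaphosphetane with loss of triphenylphosphine oxide, gives the C5=C6 double bond. The closest known reaction type is the Schweizer annulation of vinyltriphenylphosphonium salts with hydroxy carbonyl compounds to 2,5-dihydrofurans, 2H-chromenes and dihydropyrans, extended here to a seven-membered ring, a lactol-masked aldehyde and a 1-alkyl-substituted alkenylphosphonium salt. The oxepine ring is closed by 7-exo-trig attack of the ylide carbon on the aldehyde (intramolecular Wittig), helped by the gem-disubstituent effect of the fully substituted C2. No new stereocentre is formed and C2 is a spectator, since no bond to it is made or broken and the amide arm cannot undergo retro-aldol cleavage. The step needs O-alkylation by the tertiary alkoxide in preference to the lactolate oxygen and Wittig closure in preference to enolisation; the conjugate addition is reversible and only ylide 20 has a productive exit, so both lactol anomers and any lactolate adduct should funnel to 21, while the position of the ring alkene is fixed by the connectivity of the two partners and its cis geometry by the ring.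

Step 11
Reactants: 22 hydroquinone
Product: 23 1,4-bis(methoxymethoxy)benzene
Conditions: MOMCl, i-Pr2NEt, CH2Cl2, 0 °C to rt
Reagents that add atoms: chloromethyl methyl ether, COCCl
Why: Standard acetal protection of both phenols gives a symmetric arene whose four ring C–H positions are equivalent and each lies ortho to a directing group.

Step 12
Reactants: 21 tert-butyl (2S)-6-[(3E)-5-(tert-butyldimethylsilyloxy)-4-methylpent-3-en-1-yl]-2-{2-[methoxy(methyl)amino]-2-oxoethyl}-2,3,4,7-tetrahydrooxepine-2-carboxylate; 23 1,4-bis(methoxymethoxy)benzene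
Product: 26 tert-butyl (2S)-2-{2-[2,5-bis(methoxymethoxy)phenyl]-2-oxoethyl}-6-[(3E)-5-(tert-butyldimethylsilyloxy)-4-methylpent-3-en-1-yl]-2,3,4,7-tetrahydrooxepine-2-carboxylate, via aryllithium 24 (not isolated), via tetrahedral lithium adduct 25 (not isolated)
Conditions: 23 (slight excess over base), n-BuLi, TMEDA, THF, 0 °C; then 21, −78 to −40 °C; aq. NH4Cl
Reagents that add atoms: none
Why: Directed ortho-lithiation gives aryllithium 24, which should add once to the Weinreb amide to give the chelated adduct 25 that releases the ketone only on quench, while the tert-butyl ester on the fully substituted carbon should not compete.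

Step 13
Reactants: 26 tert-butyl (2S)-2-{2-[2,5-bis(methoxymethoxy)phenyl]-2-oxoethyl}-6-[(3E)-5-(tert-butyldimethylsilyloxy)-4-methylpent-3-en-1-yl]-2,3,4,7-tetrahydrooxepine-2-carboxylate
Product: 27 (2S)-2-[2-(2,5-dihydroxyphenyl)-2-oxoethyl]-6-[(3E)-5-hydroxy-4-methylpent-3-en-1-yl]-2,3,4,7-tetrahydrooxepine-2-carboxylic acid
Conditions: TFA/CH2Cl2/H2O, 0 °C to rt, argon
Reagents that add atoms: none
Why: Brønsted-acid solvolysis should remove the tert-butyl ester, both aryl methoxymethyl acetals and the primary silyl ether in one operation, whereas the ring allylic ether and the allylic alcohol, which could ionise only to primary/secondary allyl cations, and the C2 centre flanked by the carboxyl group should persist.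

**Compound list**
1 | di-tert-butyl oxalate | CC(C)(C)OC(=O)C(=O)OC(C)(C)C | starting material
2 | but-3-enylmagnesium bromide | C=CCC[Mg]Br | starting material
3 | bromomagnesium salt of tert-butyl 2-tert-butoxy-2-hydroxyhex-5-enoate (tetrahedral adduct) | C=CCCC(O[Mg]Br)(OC(C)(C)C)C(=O)OC(C)(C)C | intermediate (not isolated)
4 | tert-butyl 2-oxohex-5-enoate | C=CCCC(=O)C(=O)OC(C)(C)C | intermediate
5 | S-ethyl thioacetate | CCSC(C)=O | starting material
6 | lithium enolate of S-ethyl thioacetate | [Li]OC(=C)SCC | intermediate (not isolated)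
7 | 1-(ethylsulfanyl)-1-(trimethylsilyloxy)ethene | C=C(O[Si](C)(C)C)SCC | intermediate
8 | tert-butyl (2S)-2-[2-(ethylsulfanyl)-2-oxoethyl]-2-(trimethylsilyloxy)hex-5-enoate | C=CCC[C@](CC(=O)SCC)(C(=O)OC(C)(C)C)O[Si](C)(C)C | intermediate (not isolated)
9 | tert-butyl (2S)-2-[2-(ethylsulfanyl)-2-oxoethyl]-2-hydroxyhex-5-enoate | C=CCC[C@](CC(=O)SCC)(C(=O)OC(C)(C)C)O | intermediate
10 | tert-butyl (2S)-2-hydroxy-2-{2-[methoxy(methyl)amino]-2-oxoethyl}hex-5-enoate | C=CCC[C@](CC(=O)N(C)OC)(C(=O)OC(C)(C)C)O | intermediate
11 | secondary ozonide (1,2,4-trioxolane) of 10 | O1OC(OC1)CC[C@](CC(=O)N(C)OC)(C(=O)OC(C)(C)C)O | intermediate (not isolated)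
12 | tert-butyl (2S)-5-hydroxy-2-{2-[methoxy(methyl)amino]-2-oxoethyl}oxolane-2-carboxylate, anomer mixture | OC1CC[C@](CC(=O)N(C)OC)(C(=O)OC(C)(C)C)O1 | intermediate
13 | 6-methylhept-5-en-2-one | CC(=O)CCC=C(C)C | starting material
14 | (5E)-7-hydroxy-6-methylhept-5-en-2-one | C/C(=C\CCC(C)=O)CO | intermediate
15 | (5E)-7-(tert-butyldimethylsilyloxy)-6-methylhept-5-en-2-one | C/C(=C\CCC(C)=O)CO[Si](C)(C)C(C)(C)C | intermediate
16 | potassium (5E)-7-(tert-butyldimethylsilyloxy)-6-methylhepta-1,5-dien-2-olate | C/C(=C\CCC(=C)O[K])CO[Si](C)(C)C(C)(C)C | intermediate (not isolated)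
17 | (5E)-7-(tert-butyldimethylsilyloxy)-6-methylhepta-1,5-dien-2-yl trifluoromethanesulfonate | C/C(=C\CCC(=C)OS(=O)(=O)C(F)(F)F)CO[Si](C)(C)C(C)(C)C | intermediate
18 | [(5E)-7-(tert-butyldimethylsilyloxy)-6-methylhepta-1,5-dien-2-yl]triphenylphosphonium trifluoromethanesulfonate | C/C(=C\CCC(=C)[P+](c1ccccc1)(c1ccccc1)c1ccccc1)CO[Si](C)(C)C(C)(C)C.[O-]S(=O)(=O)C(F)(F)F | intermediate
19 | sodium (2S)-alkoxide of tert-butyl 2-hydroxy-2-{2-[methoxy(methyl)amino]-2-oxoethyl}-5-oxopentanoate (open form of 12) | O=CCC[C@](CC(=O)N(C)OC)(C(=O)OC(C)(C)C)[O-].[Na+] | intermediate (not isolated)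
20 | tert-butyl (2S)-2-{[(5E)-7-(tert-butyldimethylsilyloxy)-6-methyl-2-(triphenylphosphoranylidene)hept-5-en-1-yl]oxy}-2-{2-[methoxy(methyl)amino]-2-oxoethyl}-5-oxopentanoate | O=CCC[C@](CC(=O)N(C)OC)(C(=O)OC(C)(C)C)OCC(CC/C=C(\C)CO[Si](C)(C)C(C)(C)C)=P(c1ccccc1)(c1ccccc1)c1ccccc1 | intermediate (not isolated)
21 | tert-butyl (2S)-6-[(3E)-5-(tert-butyldimethylsilyloxy)-4-methylpent-3-en-1-yl]-2-{2-[methoxy(methyl)amino]-2-oxoethyl}-2,3,4,7-tetrahydrooxepine-2-carboxylate | C/C(=C\CCC1=CCC[C@](CC(=O)N(C)OC)(C(=O)OC(C)(C)C)OC1)CO[Si](C)(C)C(C)(C)C | intermediate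
22 | hydroquinone | Oc1ccc(O)cc1 | starting material
23 | 1,4-bis(methoxymethoxy)benzene | COCOc1ccc(OCOC)cc1 | intermediate
24 | 2,5-bis(methoxymethoxy)phenyllithium | [Li]c1cc(OCOC)ccc1OCOC | intermediate (not isolated)
25 | lithium alkoxide of the N-methoxy-N-methyl hemiaminal formed from 21 and 24 | C/C(=C\CCC1=CCC[C@](CC(O[Li])(N(C)OC)c2cc(OCOC)ccc2OCOC)(C(=O)OC(C)(C)C)OC1)CO[Si](C)(C)C(C)(C)C | intermediate (not isolated)
26 | tert-butyl (2S)-2-{2-[2,5-bis(methoxymethoxy)phenyl]-2-oxoethyl}-6-[(3E)-5-(tert-butyldimethylsilyloxy)-4-methylpent-3-en-1-yl]-2,3,4,7-tetrahydrooxepine-2-carboxylate | C/C(=C\CCC1=CCC[C@](CC(=O)c2cc(OCOC)ccc2OCOC)(C(=O)OC(C)(C)C)OC1)CO[Si](C)(C)C(C)(C)C | intermediate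
27 | (2S)-2-[2-(2,5-dihydroxyphenyl)-2-oxoethyl]-6-[(3E)-5-hydroxy-4-methylpent-3-en-1-yl]-2,3,4,7-tetrahydrooxepine-2-carboxylic acid | C/C(=C\CCC1=CCC[C@](CC(=O)c2cc(O)ccc2O)(C(=O)O)OC1)CO | target

**Totals**
Total step count: 13. Longest linear sequence: 7 steps (steps 1, 3, 4, 5, 10, 12, 13; the phosphonium branch, steps 6–9 then 10, 12, 13, is equally long).

**Steps most likely to fail**

Step 10. The phosphonium salt may be consumed unproductively by addition of the lactolate oxygen, base may isomerise the alkenylphosphonium salt to an allylic ylide, or the ylide may enolise the aldehyde instead of closing the seven-membered ring. The fallback builds the same two bonds in two known operations and sets out from enol triflate 17 and alkene 10. Stille coupling of 17 with Bu3SnCH2OH (Pd(PPh3)4, LiCl, dioxane, 90 °C) should give the allylic alcohol (5E)-7-(tert-butyldimethylsilyloxy)-6-methyl-2-methylidenehept-5-en-1-ol F1, and Appel bromination (CBr4, PPh3, CH2Cl2) the allylic bromide (5E)-1-bromo-7-(tert-butyldimethylsilyloxy)-6-methyl-2-methylidenehept-5-ene F2. Williamson etherification of the sodium alkoxide of 10 with F2 (NaH, Bu4NI, DMF, 0 °C) should give the diene ether tert-butyl (2S)-2-{[(5E)-7-(tert-butyldimethylsilyloxy)-6-methyl-2-methylidenehept-5-en-1-yl]oxy}-2-{2-[methoxy(methyl)amino]-2-oxoethyl}hex-5-enoate F3. Ring-closing metathesis with the second-generation Grubbs catalyst (CH2Cl2, 40 °C) between the terminal and the 1,1-disubstituted alkene then returns to 21.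

Step 13. Acid may ionise an allylic C–O bond, the liberated tert-butyl and methoxymethyl cations may alkylate the electron-rich hydroquinone, or the ring oxygen may be lost by acid-promoted β-elimination from the ketone. The fallback is a staged deprotection without strong protic acid and sets out from 26. ZnBr2 and n-PrSH (CH2Cl2, 0 °C) should cleave only the two aryl methoxymethyl ethers to give tert-butyl (2S)-6-[(3E)-5-(tert-butyldimethylsilyloxy)-4-methylpent-3-en-1-yl]-2-[2-(2,5-dihydroxyphenyl)-2-oxoethyl]-2,3,4,7-tetrahydrooxepine-2-carboxylate F6. Excess ZnBr2 (CH2Cl2, rt; chelation-assisted cleavage of the α-alkoxy tert-butyl ester) should then give (2S)-6-[(3E)-5-(tert-butyldimethylsilyloxy)-4-methylpent-3-en-1-yl]-2-[2-(2,5-dihydroxyphenyl)-2-oxoethyl]-2,3,4,7-tetrahydrooxepine-2-carboxylic acid F7. HF·pyridine (THF, 0 °C) removes the silyl ether and returns to 27.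

Step 12. The aryllithium may act as a base on the methylene next to the amide, after which β-elimination would open the oxepine, or it may fail to discriminate fully between the amide and the ester. The fallback goes through the aldehyde oxidation level and sets out from 21. Reduction with i-Bu2AlH (THF, −78 °C) should give tert-butyl (2S)-6-[(3E)-5-(tert-butyldimethylsilyloxy)-4-methylpent-3-en-1-yl]-2-(2-oxoethyl)-2,3,4,7-tetrahydrooxepine-2-carboxylate F4. Fast 1,2-addition of aryllithium 24 (THF, −78 °C) should give the benzylic alcohol tert-butyl (2S)-2-{2-[2,5-bis(methoxymethoxy)phenyl]-2-hydroxyethyl}-6-[(3E)-5-(tert-butyldimethylsilyloxy)-4-methylpent-3-en-1-yl]-2,3,4,7-tetrahydrooxepine-2-carboxylate F5 as a mixture of carbinol epimers. Oxidation with Dess–Martin periodinane (NaHCO3, CH2Cl2) removes that extra stereocentre and returns to 26.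

**Further compounds**
F1 | step 10 | (5E)-7-(tert-butyldimethylsilyloxy)-6-methyl-2-methylidenehept-5-en-1-ol | C/C(=C\CCC(=C)CO)CO[Si](C)(C)C(C)(C)C
F2 | step 10 | (5E)-1-bromo-7-(tert-butyldimethylsilyloxy)-6-methyl-2-methylidenehept-5-ene | C/C(=C\CCC(=C)CBr)CO[Si](C)(C)C(C)(C)C
F3 | step 10 | tert-butyl (2S)-2-{[(5E)-7-(tert-butyldimethylsilyloxy)-6-methyl-2-methylidenehept-5-en-1-yl]oxy}-2-{2-[methoxy(methyl)amino]-2-oxoethyl}hex-5-enoate | C=CCC[C@](CC(=O)N(C)OC)(C(=O)OC(C)(C)C)OCC(=C)CC/C=C(\C)CO[Si](C)(C)C(C)(C)C
F4 | step 12 | tert-butyl (2S)-6-[(3E)-5-(tert-butyldimethylsilyloxy)-4-methylpent-3-en-1-yl]-2-(2-oxoethyl)-2,3,4,7-tetrahydrooxepine-2-carboxylate | C/C(=C\CCC1=CCC[C@](CC=O)(C(=O)OC(C)(C)C)OC1)CO[Si](C)(C)C(C)(C)C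
F5 | step 12 | tert-butyl (2S)-2-{2-[2,5-bis(methoxymethoxy)phenyl]-2-hydroxyethyl}-6-[(3E)-5-(tert-butyldimethylsilyloxy)-4-methylpent-3-en-1-yl]-2,3,4,7-tetrahydrooxepine-2-carboxylate, carbinol epimers | C/C(=C\CCC1=CCC[C@](CC(O)c2cc(OCOC)ccc2OCOC)(C(=O)OC(C)(C)C)OC1)CO[Si](C)(C)C(C)(C)C
F6 | step 13 | tert-butyl (2S)-6-[(3E)-5-(tert-butyldimethylsilyloxy)-4-methylpent-3-en-1-yl]-2-[2-(2,5-dihydroxyphenyl)-2-oxoethyl]-2,3,4,7-tetrahydrooxepine-2-carboxylate | C/C(=C\CCC1=CCC[C@](CC(=O)c2cc(O)ccc2O)(C(=O)OC(C)(C)C)OC1)CO[Si](C)(C)C(C)(C)C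
F7 | step 13 | (2S)-6-[(3E)-5-(tert-butyldimethylsilyloxy)-4-methylpent-3-en-1-yl]-2-[2-(2,5-dihydroxyphenyl)-2-oxoethyl]-2,3,4,7-tetrahydrooxepine-2-carboxylic acid | C/C(=C\CCC1=CCC[C@](CC(=O)c2cc(O)ccc2O)(C(=O)O)OC1)CO[Si](C)(C)C(C)(C)C
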